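**Retrosynthetic overview**

- The target comes from its tris-silyl form (two aryl TBS ethers, the central 5',6'-diol tied up as a di-tert-butylsilylene) by buffered fluoride desilylation as the last step.
- Key disconnection: both oxirane rings are made in one operation by twofold reagent-controlled Shi epoxidation of the 4,5-alkenes of a bis[(2Z,4E)-hexa-2,4-dienoate]; all four stereocentres are set here.
- The terphenyl is cut at both aryl–aryl bonds: twofold Negishi coupling of a central-ring dibromide that already carries both dienoates.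
- The dibromide diester comes from (2Z,4E)-hexa-2,4-dienoic acid (Still–Gennari olefination of crotonaldehyde) and a dibromocatechol made from bromanilic acid by silylene trapping of its ortho-quinone tautomer, then reduction.
- Ring order: all three benzene rings are bought; the dioxasilole ring (temporary) is closed in step 2; both oxiranes are closed together in step 5; the dioxasilole is opened in step 6.

Assumption: the L-fructose-derived enantiomer of the Shi ketone (1,2:4,5-di-O-isopropylidene-β-L-erythro-2,3-hexodiulo-2,6-pyranose) is bought, or otherwise made from L-sorbose.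
Assumption: half-reacted species of the twofold steps are numbered as in-flask intermediates; in the last step the three silyl groups fall in no fixed order, so the partly desilylated species are not numbered.

**Step 1**
Reactants: 1 (2E)-but-2-enal (crotonaldehyde); 2 methyl 2-[bis(2,2,2-trifluoroethoxy)phosphoryl]acetate
Product: 4 (2Z,4E)-hexa-2,4-dienoic acid, via methyl ester 3 (not isolated)
Conditions: 2, KN(SiMe3)2, 18-crown-6, THF, −78 °C, then 1; then LiOH·H2O, H2O, 0 °C → rt; 1 M HCl to pH 3 at 0 °C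
Reagents that add atoms: lithium hydroxide, [Li+].[OH-]
Why: Still–Gennari variant of the Horner–Wadsworth–Emmons olefination gives the 2Z alkene under kinetic control (fast collapse of the erythro adduct of the electron-poor phosphonate), the 4E alkene is carried over from crotonaldehyde, and saponification in the same flask avoids isolating the volatile ester without touching the alkene geometry.

**Step 2**
Reactants: 5 bromanilic acid (2,5-dibromo-3,6-dihydroxycyclohexa-2,5-diene-1,4-dione)
Product: 7 4,7-dibromo-2,2-di-tert-butyl-1,3,2-benzodioxasilole-5,6-diol, via ortho-quinone silylene 6 (not isolated)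
Conditions: 2,6-lutidine (2.2 equiv), MeCN/CH2Cl2, −40 °C, slow addition of tBu2Si(OTf)2 (1.05 equiv), → 0 °C; then Hantzsch ester (diethyl 2,6-dimethyl-1,4-dihydropyridine-3,5-dicarboxylate, 1.1 equiv), 0 °C, argon; 7 is used at once
Reagents that add atoms: di-tert-butylsilyl bis(trifluoromethanesulfonate), CC(C)(C)[Si](OS(=O)(=O)C(F)(F)F)(OS(=O)(=O)C(F)(F)F)C(C)(C)C
Why: Proposed new method: the bromanilate dianion is a bis(vinylogous carboxylate), so after the first O-silylation the second Si–OTf can only be reached by the neighbouring oxygen (five-membered ring closure), which locks the ortho-quinone tautomer 6 and blocks exactly one oxygen pair, and hydride transfer from the Hantzsch ester (as in the oxidation of dihydropyridines by halogenated ortho-quinones) then gives catechol 7; the closest known reactions are di-tert-butylsilylene protection of catechols and 1,2-diols with tBu2Si(OTf)2, chelation of 2,5-dihydroxy-1,4-benzoquinone dianions through adjacent oxygens, and condensation of these quinones with 1,2-diamines as their ortho-quinone tautomers.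

**Step 3**
Reactants: 7 4,7-dibromo-2,2-di-tert-butyl-1,3,2-benzodioxasilole-5,6-diol; 4 (2Z,4E)-hexa-2,4-dienoic acid (2.4 equiv)
Product: 10 4,7-dibromo-2,2-di-tert-butyl-1,3,2-benzodioxasilole-5,6-diyl bis[(2Z,4E)-hexa-2,4-dienoate], via acid chloride 8 (not isolated), via monoester 9 (not isolated)
Conditions: 4, 1-chloro-N,N,2-trimethylprop-1-en-1-amine (Ghosez reagent), CH2Cl2, 0 °C; then 7, 2,4,6-collidine, CH2Cl2, −20 → 0 °C
Reagents that add atoms: none
Why: O-acylation of the acidic catechol hydroxyls by an acid chloride made under neutral conditions, with a hindered non-nucleophilic pyridine base, avoids vinylketene formation (deconjugation) and nucleophile-induced Z to E isomerisation (acid chloride esterification, no stereocentre formed).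

**Step 4**
Reactants: 10 4,7-dibromo-2,2-di-tert-butyl-1,3,2-benzodioxasilole-5,6-diyl bis[(2Z,4E)-hexa-2,4-dienoate]; 11 (4-bromophenoxy)(tert-butyl)dimethylsilane (3 equiv)
Product: 15 2,2-di-tert-butyl-4,7-bis{4-[(tert-butyldimethylsilyl)oxy]phenyl}-1,3,2-benzodioxasilole-5,6-diyl bis[(2Z,4E)-hexa-2,4-dienoate], via Grignard reagent 12 (not isolated), via arylzinc chloride 13 (not isolated), via monoaryl bromide 14 (not isolated)
Conditions: 11, Mg, THF, rt; ZnCl2 (1.1 equiv per Mg), THF, 0 °C; then 10, Pd(OAc)2 (5 mol%), SPhos (2-dicyclohexylphosphino-2',6'-dimethoxybiphenyl, 10 mol%), THF, 45 °C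
Reagents that add atoms: none
Why: Negishi cross-coupling, in which zerovalent palladium with SPhos inserts into the hindered electron-rich C–Br bonds and the arylzinc chloride transmetalates without base or water, so the aryl esters, Z-dienoates, silyl ethers and dioxasilole never meet hydroxide (no stereocentre formed).

**Step 5**
Reactants: 15 2,2-di-tert-butyl-4,7-bis{4-[(tert-butyldimethylsilyl)oxy]phenyl}-1,3,2-benzodioxasilole-5,6-diyl bis[(2Z,4E)-hexa-2,4-dienoate]
Product: 17 2,2-di-tert-butyl-4,7-bis{4-[(tert-butyldimethylsilyl)oxy]phenyl}-1,3,2-benzodioxasilole-5,6-diyl bis{(2Z)-3-[(2S,3S)-3-methyloxiran-2-yl]prop-2-enoate}, via monoepoxide 16 (not isolated)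
Conditions: L-fructose-derived Shi ketone (0.6 equiv, 0.3 per alkene), KHSO5 (as 2KHSO5·KHSO4·K2SO4, 3 equiv), K2CO3 added alongside to hold pH 9.5–10, Bu4NHSO4 (cat.), MeCN/CH2(OMe)2/aq. Na2B4O7 buffer, −5 → 0 °C, 3 h
Reagents that add atoms: potassium peroxymonosulfate, [K+].[O-]S(=O)(=O)OO
Why: twofold Shi epoxidation, in which the chiral dioxirane from the L-fructose-derived ketone transfers oxygen through the spiro transition state to the electron-richer trans 4,5-alkene of each dienoate (the D-fructose ketone gives R,R-epoxides from trans-alkenes, so its enantiomer gives 4S,5S), the ester-conjugated Z-2,3-alkenes are too electron-poor to react, and the two-site statistics turn the minor enantiomeric pathway into a separable diastereomer.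

**Step 6**
Reactants: 17 2,2-di-tert-butyl-4,7-bis{4-[(tert-butyldimethylsilyl)oxy]phenyl}-1,3,2-benzodioxasilole-5,6-diyl bis{(2Z)-3-[(2S,3S)-3-methyloxiran-2-yl]prop-2-enoate}
Product: 18 4,4'',5',6'-tetrahydroxy-[1,1':4',1''-terphenyl]-2',3'-diyl bis{(2Z)-3-[(2S,3S)-3-methyloxiran-2-yl]prop-2-enoate} (CNP0249450.1)
Conditions: Bu4NF/AcOH (1:1, 5 equiv), THF, 0 °C; pH 5 buffer work-up, reversed-phase purification
Reagents that add atoms: none
Why: fluoride-induced desilylation, driven by Si–F bond strength, cleaves both aryl silyl ethers and the strained dioxasilole, and the acetic acid buffer keeps free phenoxide and strong acid away from the aryl esters, Z-enoates and vinyl epoxides (stereocentres untouched).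

**Compound list**

1 | (2E)-but-2-enal (crotonaldehyde) | C/C=C/C=O | starting material
2 | methyl 2-[bis(2,2,2-trifluoroethoxy)phosphoryl]acetate | COC(=O)CP(=O)(OCC(F)(F)F)OCC(F)(F)F | starting material
3 | methyl (2Z,4E)-hexa-2,4-dienoate | C/C=C/C=C\C(=O)OC | intermediate
4 | (2Z,4E)-hexa-2,4-dienoic acid | C/C=C/C=C\C(=O)O | intermediate
5 | bromanilic acid (2,5-dibromo-3,6-dihydroxycyclohexa-2,5-diene-1,4-dione) | O=C1C(O)=C(Br)C(=O)C(O)=C1Br | starting material
6 | 4,7-dibromo-2,2-di-tert-butyl-1,3,2-benzodioxasilole-5,6-dione | CC(C)(C)[Si]1(C(C)(C)C)OC2=C(Br)C(=O)C(=O)C(Br)=C2O1 | intermediate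
7 | 4,7-dibromo-2,2-di-tert-butyl-1,3,2-benzodioxasilole-5,6-diol | CC(C)(C)[Si]1(C(C)(C)C)Oc2c(Br)c(O)c(O)c(Br)c2O1 | intermediate
8 | (2Z,4E)-hexa-2,4-dienoyl chloride | C/C=C/C=C\C(=O)Cl | intermediate
9 | 4,7-dibromo-2,2-di-tert-butyl-6-hydroxy-1,3,2-benzodioxasilol-5-yl (2Z,4E)-hexa-2,4-dienoate | C/C=C/C=C\C(=O)Oc1c(O)c(Br)c2O[Si](C(C)(C)C)(C(C)(C)C)Oc2c1Br | intermediate
10 | 4,7-dibromo-2,2-di-tert-butyl-1,3,2-benzodioxasilole-5,6-diyl bis[(2Z,4E)-hexa-2,4-dienoate] | C/C=C/C=C\C(=O)Oc1c(OC(=O)/C=C\C=C\C)c(Br)c2O[Si](C(C)(C)C)(C(C)(C)C)Oc2c1Br | intermediate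
11 | (4-bromophenoxy)(tert-butyl)dimethylsilane | CC(C)(C)[Si](C)(C)Oc1ccc(Br)cc1 | starting material
12 | {4-[(tert-butyldimethylsilyl)oxy]phenyl}magnesium bromide | CC(C)(C)[Si](C)(C)Oc1ccc([Mg]Br)cc1 | intermediate
13 | chloro{4-[(tert-butyldimethylsilyl)oxy]phenyl}zinc | CC(C)(C)[Si](C)(C)Oc1ccc([Zn]Cl)cc1 | intermediate
14 | 7-bromo-2,2-di-tert-butyl-4-{4-[(tert-butyldimethylsilyl)oxy]phenyl}-1,3,2-benzodioxasilole-5,6-diyl bis[(2Z,4E)-hexa-2,4-dienoate] | C/C=C/C=C\C(=O)Oc1c(OC(=O)/C=C\C=C\C)c(-c3ccc(O[Si](C)(C)C(C)(C)C)cc3)c2O[Si](C(C)(C)C)(C(C)(C)C)Oc2c1Br | intermediate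
15 | 2,2-di-tert-butyl-4,7-bis{4-[(tert-butyldimethylsilyl)oxy]phenyl}-1,3,2-benzodioxasilole-5,6-diyl bis[(2Z,4E)-hexa-2,4-dienoate] | C/C=C/C=C\C(=O)Oc1c(OC(=O)/C=C\C=C\C)c(-c3ccc(O[Si](C)(C)C(C)(C)C)cc3)c2O[Si](C(C)(C)C)(C(C)(C)C)Oc2c1-c4ccc(O[Si](C)(C)C(C)(C)C)cc4 | intermediate
16 | 2,2-di-tert-butyl-4,7-bis{4-[(tert-butyldimethylsilyl)oxy]phenyl}-6-{[(2Z,4E)-hexa-2,4-dienoyl]oxy}-1,3,2-benzodioxasilol-5-yl (2Z)-3-[(2S,3S)-3-methyloxiran-2-yl]prop-2-enoate | C[C@@H]1O[C@H]1/C=C\C(=O)Oc1c(OC(=O)/C=C\C=C\C)c(-c3ccc(O[Si](C)(C)C(C)(C)C)cc3)c2O[Si](C(C)(C)C)(C(C)(C)C)Oc2c1-c4ccc(O[Si](C)(C)C(C)(C)C)cc4 | intermediate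
17 | 2,2-di-tert-butyl-4,7-bis{4-[(tert-butyldimethylsilyl)oxy]phenyl}-1,3,2-benzodioxasilole-5,6-diyl bis{(2Z)-3-[(2S,3S)-3-methyloxiran-2-yl]prop-2-enoate} | C[C@@H]1O[C@H]1/C=C\C(=O)Oc1c(OC(=O)/C=C\[C@@H]2O[C@H]2C)c(-c3ccc(O[Si](C)(C)C(C)(C)C)cc3)c2O[Si](C(C)(C)C)(C(C)(C)C)Oc2c1-c4ccc(O[Si](C)(C)C(C)(C)C)cc4 | intermediate
18 | 4,4'',5',6'-tetrahydroxy-[1,1':4',1''-terphenyl]-2',3'-diyl bis{(2Z)-3-[(2S,3S)-3-methyloxiran-2-yl]prop-2-enoate} (CNP0249450.1) | C[C@@H]1O[C@H]1/C=C\C(=O)Oc1c(OC(=O)/C=C\[C@@H]2O[C@H]2C)c(-c2ccc(O)cc2)c(O)c(O)c1-c1ccc(O)cc1 | target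

**Totals**

Total step count: 6.
Longest linear sequence: 5 steps (2, 3, 4, 5, 6 from bromanilic acid; equally 1, 3, 4, 5, 6 from crotonaldehyde).

**Steps most likely to fail, with fallbacks**

Step 2 (silylene trapping of the ortho-quinone tautomer) is unprecedented. The silyl bis(triflate) may give oligomeric silyl esters, or 6 may hydrolyse before it is reduced. The fallback inverts the order, so that the differentiation becomes statistical instead of tautomer-controlled. It sets out from 5, which is reduced first (Na2S2O4, EtOAc/H2O) to 3,6-dibromobenzene-1,2,4,5-tetraol F1. F1 is then treated with only 0.5 equiv of tBu2Si(OTf)2 (2,6-lutidine, MeCN, −40 °C, slow addition). This gives the mono-silylene beside recovered F1 (air re-oxidises it to 5, which is recycled) and a little bis-silylene. The route is rejoined at 7.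

Step 4 (twofold Negishi coupling on the diester) may fail through ester cleavage, Z to E drift of the dienoates at palladium, or sluggish insertion next to the acyloxy groups. The fallback puts the aryl groups on before the dienoates. It sets out from 7, which pivaloyl chloride and pyridine convert to 4,7-dibromo-2,2-di-tert-butyl-1,3,2-benzodioxasilole-5,6-diyl bis(2,2-dimethylpropanoate) F2. Twofold Negishi coupling of F2 with 13 (Pd(OAc)2, SPhos, THF, 60 °C) gives 2,2-di-tert-butyl-4,7-bis{4-[(tert-butyldimethylsilyl)oxy]phenyl}-1,3,2-benzodioxasilole-5,6-diyl bis(2,2-dimethylpropanoate) F3. iBu2AlH (CH2Cl2, −78 °C) removes both pivalates to give 2,2-di-tert-butyl-4,7-bis{4-[(tert-butyldimethylsilyl)oxy]phenyl}-1,3,2-benzodioxasilole-5,6-diol F4. F4 is acylated with 8 and 2,4,6-collidine as in step 3, and the route is rejoined at 15.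

Step 5 (twofold Shi epoxidation) may stall at 16, or the pH 10 medium may cleave the aryl esters or the dioxasilole faster than the second oxirane forms. The fallback makes the oxirane on the small ester and brings both in by acylation. It sets out from 3, isolated from step 1 by leaving out the LiOH. Epoxidation of 3 with the same ketone and KHSO5 gives methyl (2Z)-3-[(2S,3S)-3-methyloxiran-2-yl]prop-2-enoate F5. LiOH converts F5 to lithium (2Z)-3-[(2S,3S)-3-methyloxiran-2-yl]prop-2-enoate F6, which is kept as the salt because the free Z-epoxy acid lactonises. Pivaloyl chloride (THF, −20 °C) turns F6 into 2,2-dimethylpropanoic (2Z)-3-[(2S,3S)-3-methyloxiran-2-yl]prop-2-enoic anhydride F7. The disodium salt (NaH, THF) of terphenyl catechol F4 from the preceding fallback is acylated with F7 at its less hindered carbonyl; F4 is needed because vinyl epoxides must not meet zerovalent palladium. The route is rejoined at 17.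

**Further compounds**

F1 | step 2 | 3,6-dibromobenzene-1,2,4,5-tetraol | Oc1c(O)c(Br)c(O)c(O)c1Br
F2 | step 4 | 4,7-dibromo-2,2-di-tert-butyl-1,3,2-benzodioxasilole-5,6-diyl bis(2,2-dimethylpropanoate) | CC(C)(C)C(=O)Oc1c(OC(=O)C(C)(C)C)c(Br)c2O[Si](C(C)(C)C)(C(C)(C)C)Oc2c1Br
F3 | step 4 | 2,2-di-tert-butyl-4,7-bis{4-[(tert-butyldimethylsilyl)oxy]phenyl}-1,3,2-benzodioxasilole-5,6-diyl bis(2,2-dimethylpropanoate) | CC(C)(C)C(=O)Oc1c(OC(=O)C(C)(C)C)c(-c3ccc(O[Si](C)(C)C(C)(C)C)cc3)c2O[Si](C(C)(C)C)(C(C)(C)C)Oc2c1-c4ccc(O[Si](C)(C)C(C)(C)C)cc4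
F4 | step 4 | 2,2-di-tert-butyl-4,7-bis{4-[(tert-butyldimethylsilyl)oxy]phenyl}-1,3,2-benzodioxasilole-5,6-diol | Oc1c(O)c(-c3ccc(O[Si](C)(C)C(C)(C)C)cc3)c2O[Si](C(C)(C)C)(C(C)(C)C)Oc2c1-c4ccc(O[Si](C)(C)C(C)(C)C)cc4
F5 | step 5 | methyl (2Z)-3-[(2S,3S)-3-methyloxiran-2-yl]prop-2-enoate | C[C@@H]1O[C@H]1/C=C\C(=O)OC
F6 | step 5 | lithium (2Z)-3-[(2S,3S)-3-methyloxiran-2-yl]prop-2-enoate | C[C@@H]1O[C@H]1/C=C\C(=O)[O-].[Li+]
F7 | step 5 | 2,2-dimethylpropanoic (2Z)-3-[(2S,3S)-3-methyloxiran-2-yl]prop-2-enoic anhydride | C[C@@H]1O[C@H]1/C=C\C(=O)OC(=O)C(C)(C)C
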